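**Strategy**

Everything rests on cutting the C7=C8 bond of a temporary α,β-unsaturated δ-lactone (ring B) that ties the C1 oxygen to the side chain on C6 of the cyclohexane (ring A: C1 angelate carbon, C3 methyl, C4 hydroxyl; chain C7–C11). Ring-closing metathesis of an acrylate on the C1 oxygen with an isopropenyl group on C6 exploits the trans-diequatorial C1–O and C6–C7 bonds of ring A and, in one operation, fuses C7–C9 to it as a rigid trans bicycle, which then directs hydride to one face of C7 and is opened at C9 by an alkenyllithium. The precursor is the acrylate of an isopulegol-like cyclohexanol with an equatorial C3 methyl and an axial C4 PMB ether.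

Key step: step 8

Assumption: the (S)-configured phosphoric acid of step 2 is taken to expose the Si face of aldehyde 2 to the boronate (the (R)-acid the Re face); if the sense were the reverse, only the antipode of the acid would change.
Remark: lithium alkoxides, copper enolates and borate esters that exist only until aqueous work-up are treated as hydrolysed there and are not listed as separate compounds.

**Route**

Step 1
Reactants: 1 4-methylpent-3-en-1-ol
Product: 2 4-methylpent-3-enal
Conditions: Dess–Martin periodinane, pyridine, CH2Cl2, 0 °C; filtered, concentrated cold, taken up in toluene and used at once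
Reagents that add atoms: none
Why: Dess–Martin oxidation takes a primary alcohol to the aldehyde under buffered, near-neutral conditions, which should keep the β,γ-alkene of 2 from moving into conjugation; no stereocentre is involved.

Step 2
Reactants: 2 4-methylpent-3-enal; 3 (E)-crotylboronic acid pinacol ester
Product: 4 (3S,4R)-3,7-dimethylocta-1,6-dien-4-ol
Conditions: (S)-3,3'-bis(2,4,6-triisopropylphenyl)-1,1'-binaphthyl-2,2'-diyl hydrogen phosphate (5 mol%), 4 Å molecular sieves, toluene, −30 °C; aq. NaHCO3 work-up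
Reagents that add atoms: none
Why: Chiral phosphoric acid-catalysed crotylboration of an aldehyde runs through a closed six-membered chair transition state, so the E geometry of 3 is translated into the anti relation of the C3 methyl and C4 hydroxyl, while the acid, hydrogen-bonded to a boronate oxygen and the formyl hydrogen, should leave only the Si face open and so set (3S,4R).

Step 3
Reactants: 4 (3S,4R)-3,7-dimethylocta-1,6-dien-4-ol
Product: 5 1-({[(3S,4R)-3,7-dimethylocta-1,6-dien-4-yl]oxy}methyl)-4-methoxybenzene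
Conditions: NaH, 4-methoxybenzyl chloride, Bu4NI (cat.), DMF, 0 °C to rt
Reagents that add atoms: 4-methoxybenzyl chloride, COc1ccc(CCl)cc1
Why: Williamson etherification of the sodium alkoxide with the benzylic chloride, iodide-catalysed, protects the C4 oxygen as an ether that tolerates the later Lewis acid, carbene, hydride and organolithium steps and is removed oxidatively at the end; no stereocentre is touched.

Step 4
Reactants: 5 1-({[(3S,4R)-3,7-dimethylocta-1,6-dien-4-yl]oxy}methyl)-4-methoxybenzene
Product: 7 (3S,4R)-4-[(4-methoxybenzyl)oxy]-3,7-dimethyloct-6-en-1-ol, via B-alkyl-9-borabicyclononane 6 (not isolated)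
Conditions: 9-BBN (9-borabicyclo[3.3.1]nonane, 1.1 equiv), THF, 0 °C to rt; then aq. NaOH, 30% H2O2, 0 °C to rt
Reagents that add atoms: hydrogen peroxide, OO
Why: Hydroboration–oxidation with the bulky 9-BBN should take the monosubstituted vinyl group in preference to the trisubstituted alkene and place boron on the terminal carbon, and alkaline peroxide then exchanges boron for hydroxyl, leaving C3 and C4 untouched.

Step 5
Reactants: 7 (3S,4R)-4-[(4-methoxybenzyl)oxy]-3,7-dimethyloct-6-en-1-ol
Product: 8 (3S,4R)-4-[(4-methoxybenzyl)oxy]-3,7-dimethyloct-6-enal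
Conditions: Dess–Martin periodinane, pyridine, CH2Cl2, rt
Reagents that add atoms: none
Why: Dess–Martin oxidation of the primary alcohol gives the aldehyde without acid or base strong enough to disturb the PMB ether, and the stereocentre C3 is β to the carbonyl and cannot enolise.

Step 6
Reactants: 8 (3S,4R)-4-[(4-methoxybenzyl)oxy]-3,7-dimethyloct-6-enal
Product: 9 (1R,2S,4R,5S)-4-[(4-methoxybenzyl)oxy]-5-methyl-2-(prop-1-en-2-yl)cyclohexan-1-ol
Conditions: ZnBr2 (1.5 equiv), CH2Cl2, 0 °C
Reagents that add atoms: none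
Why: Lewis acid-promoted intramolecular carbonyl-ene cyclisation of the citronellal type passes through a chair transition state with the zinc-bound carbonyl oxygen, the reacting alkene terminus and the C3 methyl equatorial, which forms the C1–C6 bond with hydroxyl and isopropenyl trans (1R at the carbinol carbon, 2S at the isopropenyl carbon), the C4 ether being forced axial by its fixed cis relation to the methyl, an arrangement that should cost less than the alternative chair with an axial methyl.

Step 7
Reactants: 9 (1R,2S,4R,5S)-4-[(4-methoxybenzyl)oxy]-5-methyl-2-(prop-1-en-2-yl)cyclohexan-1-ol; 10 acryloyl chloride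
Product: 11 (1R,2S,4R,5S)-4-[(4-methoxybenzyl)oxy]-5-methyl-2-(prop-1-en-2-yl)cyclohexyl acrylate
Conditions: Et3N, DMAP (cat.), CH2Cl2, −20 to 0 °C
Reagents that add atoms: none
Why: DMAP-assisted O-acylation of the secondary equatorial alcohol with an acid chloride installs the acrylate with retention at C1, the low temperature holding back amine conjugate addition to the acrylate.

Step 8
Reactants: 11 (1R,2S,4R,5S)-4-[(4-methoxybenzyl)oxy]-5-methyl-2-(prop-1-en-2-yl)cyclohexyl acrylate
Product: 12 (4aS,6R,7S,8aR)-6-[(4-methoxybenzyl)oxy]-4,7-dimethyl-4a,5,6,7,8,8a-hexahydro-2H-chromen-2-one (trans-fused)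
Conditions: second-generation Grubbs catalyst RuCl2(H2IMes)(PCy3)(=CHPh) (5 mol%, two portions), CH2Cl2 (0.005 M), 40 °C, argon sparge
Reagents that add atoms: none
Why: The ruthenium benzylidene exchanges onto one of the two terminal alkenes, the new carbene adds across the other C=C to a ruthenacyclobutane, and cycloreversion expels ethylene and leaves the C7=C8 bond; this is the known ring-closing metathesis of an acrylate ester with a 1,1-disubstituted alkene to a 4-methyl-5,6-dihydropyran-2-one. The one ring closed is the six-membered lactone O–C1–C6–C7=C8–C9, closed by forming its endocyclic alkene between the acrylate α-carbon (C8) and the internal isopropenyl carbon (C7), the ester C–O bond and the C1–C6 bond being already in place. No stereocentre is created: the C7=C8 geometry is necessarily cis within the ring and the four stereocentres of ring A are untouched. The step needs ring closure to win over intermolecular metathesis of the acrylate termini, and this is secured by high dilution, by removal of ethylene and by the trans-diequatorial C1–O and C6–C7 bonds of the cyclohexane chair, which hold the two alkenes within reach and lead to an unstrained trans-fused bicycle. The PMB ether and the ring methyl are remote spectators that should not bind ruthenium.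

Step 9
Reactants: 12 (4aS,6R,7S,8aR)-6-[(4-methoxybenzyl)oxy]-4,7-dimethyl-4a,5,6,7,8,8a-hexahydro-2H-chromen-2-one
Product: 13 (4R,4aS,6R,7S,8aR)-6-[(4-methoxybenzyl)oxy]-4,7-dimethyloctahydro-2H-chromen-2-one
Conditions: [(Ph3P)CuH]6 (0.5 equiv), H2O (5 equiv), degassed toluene, rt
Reagents that add atoms: none
Why: Copper hydride conjugate reduction of an α,β-unsaturated lactone delivers hydride to the β-carbon C7 along the axial line of the trans-fused half-chair, anti to the axial hydrogen on C6 and through a chair-like copper enolate, so the C7 methyl should end equatorial (7R in the chain numbering, 4R in the chromanone), and water then protonates the enolate at C8.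

Step 10
Reactants: 13 (4R,4aS,6R,7S,8aR)-6-[(4-methoxybenzyl)oxy]-4,7-dimethyloctahydro-2H-chromen-2-one; 14 1-bromo-2-methylprop-1-ene
Product: 16 (6R)-6-[(1S,2R,4S,5R)-2-hydroxy-5-[(4-methoxybenzyl)oxy]-4-methylcyclohexyl]-2-methylhept-2-en-4-one, via 2-methylprop-1-enyllithium 15 (not isolated)
Conditions: 14, tBuLi (2 equiv per 14), Et2O, −78 °C; 15 (1.1 equiv) cannulated into 13 in THF, −78 °C; AcOH in THF at −78 °C, then rt
Reagents that add atoms: none
Why: Acyl substitution of the δ-lactone by an alkenyllithium made by bromine–lithium exchange gives a lithium hemiketalate that is stable at −78 °C and collapses only on the cold acid quench, which should hold the reaction at one addition and release the C1 hydroxyl and the C9 enone with C10 and C11 in place; no stereocentre is touched.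

Step 11
Reactants: 16 (6R)-6-[(1S,2R,4S,5R)-2-hydroxy-5-[(4-methoxybenzyl)oxy]-4-methylcyclohexyl]-2-methylhept-2-en-4-one; 17 angelic acid
Product: 19 (1R,2S,4R,5S)-4-[(4-methoxybenzyl)oxy]-5-methyl-2-[(2R)-6-methyl-4-oxohept-5-en-2-yl]cyclohexyl (2Z)-2-methylbut-2-enoate, via angelic 2,4,6-trichlorobenzoic anhydride 18 (not isolated)
Conditions: 17, 2,4,6-trichlorobenzoyl chloride, Et3N, toluene, rt; then 16, toluene, 80 °C (no DMAP)
Reagents that add atoms: none
Why: Yamaguchi mixed-anhydride esterification run without a nucleophilic catalyst sends the C1 hydroxyl to the unhindered angeloyl carbonyl of 18 and avoids the addition–elimination path that would turn the Z-alkene into the tiglate, with retention at C1.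

Step 12
Reactants: 19 (1R,2S,4R,5S)-4-[(4-methoxybenzyl)oxy]-5-methyl-2-[(2R)-6-methyl-4-oxohept-5-en-2-yl]cyclohexyl (2Z)-2-methylbut-2-enoate
Product: 20 (1R,2S,4R,5S)-2-[(2R,4R)-4-hydroxy-6-methylhept-5-en-2-yl]-4-[(4-methoxybenzyl)oxy]-5-methylcyclohexyl (2Z)-2-methylbut-2-enoate
Conditions: (S)-2-methyl-CBS-oxazaborolidine [(S)-1-methyl-3,3-diphenyltetrahydro-1H,3H-pyrrolo[1,2-c][1,3,2]oxazaborole] (0.5 equiv), catecholborane (2 equiv), toluene, −78 °C; MeOH, then aq. NaHCO3
Reagents that add atoms: none
Why: Corey–Bakshi–Shibata reduction, in which the ketone should bind the ring boron with the bulkier 2-methylprop-1-enyl arm turned away from the catalyst so that hydride from the nitrogen-bound borane reaches the carbonyl face that gives the 9R alcohol (the sense expected with the S catalyst when the alkenyl group is the large substituent), while the low temperature keeps the reduction 1,2 and spares the angelate.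

Step 13
Reactants: 20 (1R,2S,4R,5S)-2-[(2R,4R)-4-hydroxy-6-methylhept-5-en-2-yl]-4-[(4-methoxybenzyl)oxy]-5-methylcyclohexyl (2Z)-2-methylbut-2-enoate
Product: 21 (1R,2S,4R,5S)-2-[(2R,4R)-4-acetoxy-6-methylhept-5-en-2-yl]-4-[(4-methoxybenzyl)oxy]-5-methylcyclohexyl (2Z)-2-methylbut-2-enoate
Conditions: Ac2O, pyridine, DMAP (cat.), CH2Cl2, 0 °C
Reagents that add atoms: acetic anhydride, CC(=O)OC(C)=O
Why: DMAP-catalysed acetylation of the secondary allylic alcohol with acetic anhydride takes place at oxygen with retention at C9, under basic conditions that do not ionise the allylic system.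

Step 14
Reactants: 21 (1R,2S,4R,5S)-2-[(2R,4R)-4-acetoxy-6-methylhept-5-en-2-yl]-4-[(4-methoxybenzyl)oxy]-5-methylcyclohexyl (2Z)-2-methylbut-2-enoate
Product: 22 (1R,2S,4R,5S)-2-[(2R,4R)-4-acetoxy-6-methylhept-5-en-2-yl]-4-hydroxy-5-methylcyclohexyl (2Z)-2-methylbut-2-enoate
Conditions: DDQ (1.3 equiv), CH2Cl2/pH 7 phosphate buffer (10:1), 0 °C
Reagents that add atoms: none
Why: Oxidative cleavage of the PMB ether by DDQ (benzylic hydride abstraction, then hydrolysis of the oxocarbenium ion) frees the axial C4 hydroxyl, the neutral buffer guarding the allylic acetate while the esters and isolated alkenes are inert to the quinone.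

**Compound list**

1 | 4-methylpent-3-en-1-ol | CC(C)=CCCO | starting material
2 | 4-methylpent-3-enal | CC(C)=CCC=O | intermediate
3 | (E)-crotylboronic acid pinacol ester | C/C=C/CB1OC(C)(C)C(C)(C)O1 | starting material
4 | (3S,4R)-3,7-dimethylocta-1,6-dien-4-ol | C=C[C@H](C)[C@H](O)CC=C(C)C | intermediate
5 | 1-({[(3S,4R)-3,7-dimethylocta-1,6-dien-4-yl]oxy}methyl)-4-methoxybenzene | C=C[C@H](C)[C@H](OCc1ccc(OC)cc1)CC=C(C)C | intermediate
6 | 9-[(3S,4R)-4-[(4-methoxybenzyl)oxy]-3,7-dimethyloct-6-en-1-yl]-9-borabicyclo[3.3.1]nonane | B1(CC[C@H](C)[C@H](OCc2ccc(OC)cc2)CC=C(C)C)C2CCCC1CCC2 | intermediate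
7 | (3S,4R)-4-[(4-methoxybenzyl)oxy]-3,7-dimethyloct-6-en-1-ol | OCC[C@H](C)[C@H](OCc1ccc(OC)cc1)CC=C(C)C | intermediate
8 | (3S,4R)-4-[(4-methoxybenzyl)oxy]-3,7-dimethyloct-6-enal | O=CC[C@H](C)[C@H](OCc1ccc(OC)cc1)CC=C(C)C | intermediate
9 | (1R,2S,4R,5S)-4-[(4-methoxybenzyl)oxy]-5-methyl-2-(prop-1-en-2-yl)cyclohexan-1-ol | O[C@@H]1C[C@H](C)[C@H](OCc2ccc(OC)cc2)C[C@H]1C(C)=C | intermediate
10 | acryloyl chloride | C=CC(Cl)=O | starting material
11 | (1R,2S,4R,5S)-4-[(4-methoxybenzyl)oxy]-5-methyl-2-(prop-1-en-2-yl)cyclohexyl acrylate | C=CC(=O)O[C@@H]1C[C@H](C)[C@H](OCc2ccc(OC)cc2)C[C@H]1C(C)=C | intermediate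
12 | (4aS,6R,7S,8aR)-6-[(4-methoxybenzyl)oxy]-4,7-dimethyl-4a,5,6,7,8,8a-hexahydro-2H-chromen-2-one | O1[C@@H]2C[C@H](C)[C@H](OCc3ccc(OC)cc3)C[C@H]2C(C)=CC1=O | intermediate
13 | (4R,4aS,6R,7S,8aR)-6-[(4-methoxybenzyl)oxy]-4,7-dimethyloctahydro-2H-chromen-2-one | O1[C@@H]2C[C@H](C)[C@H](OCc3ccc(OC)cc3)C[C@H]2[C@H](C)CC1=O | intermediate
14 | 1-bromo-2-methylprop-1-ene | CC(C)=CBr | starting material
15 | 2-methylprop-1-enyllithium | [Li]C=C(C)C | intermediate
16 | (6R)-6-[(1S,2R,4S,5R)-2-hydroxy-5-[(4-methoxybenzyl)oxy]-4-methylcyclohexyl]-2-methylhept-2-en-4-one | O[C@@H]1C[C@H](C)[C@H](OCc2ccc(OC)cc2)C[C@H]1[C@H](C)CC(=O)C=C(C)C | intermediate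
17 | angelic acid, (2Z)-2-methylbut-2-enoic acid | C/C=C(/C)C(=O)O | starting material
18 | (2Z)-2-methylbut-2-enoic 2,4,6-trichlorobenzoic anhydride | C/C=C(/C)C(=O)OC(=O)c1c(Cl)cc(Cl)cc1Cl | intermediate
19 | (1R,2S,4R,5S)-4-[(4-methoxybenzyl)oxy]-5-methyl-2-[(2R)-6-methyl-4-oxohept-5-en-2-yl]cyclohexyl (2Z)-2-methylbut-2-enoate | C/C=C(/C)C(=O)O[C@@H]1C[C@H](C)[C@H](OCc2ccc(OC)cc2)C[C@H]1[C@H](C)CC(=O)C=C(C)C | intermediate
20 | (1R,2S,4R,5S)-2-[(2R,4R)-4-hydroxy-6-methylhept-5-en-2-yl]-4-[(4-methoxybenzyl)oxy]-5-methylcyclohexyl (2Z)-2-methylbut-2-enoate | C/C=C(/C)C(=O)O[C@@H]1C[C@H](C)[C@H](OCc2ccc(OC)cc2)C[C@H]1[C@H](C)C[C@H](C=C(C)C)O | intermediate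
21 | (1R,2S,4R,5S)-2-[(2R,4R)-4-acetoxy-6-methylhept-5-en-2-yl]-4-[(4-methoxybenzyl)oxy]-5-methylcyclohexyl (2Z)-2-methylbut-2-enoate | C/C=C(/C)C(=O)O[C@@H]1C[C@H](C)[C@H](OCc2ccc(OC)cc2)C[C@H]1[C@H](C)C[C@H](C=C(C)C)OC(C)=O | intermediate
22 | (1R,2S,4R,5S)-2-[(2R,4R)-4-acetoxy-6-methylhept-5-en-2-yl]-4-hydroxy-5-methylcyclohexyl (2Z)-2-methylbut-2-enoate | C/C=C(/C)C(=O)O[C@@H]1C[C@H](C)[C@H](O)C[C@H]1[C@H](C)C[C@H](C=C(C)C)OC(C)=O | target

**Step count**

Total steps: 14. Longest linear sequence: 14 steps (1 to 22).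

**Steps most likely to fail**

Step 8 (ring-closing metathesis). The carbene may load on the acrylate and be used up in intermolecular coupling, or decompose before it engages the hindered 1,1-disubstituted alkene, so that closure stalls or gives dimers. The fallback forms the same C7=C8 bond by an intramolecular Horner–Wadsworth–Emmons olefination. It sets out from 9: esterification with diethylphosphonoacetic acid (EDC·HCl, DMAP, CH2Cl2) should give (1R,2S,4R,5S)-4-[(4-methoxybenzyl)oxy]-5-methyl-2-(prop-1-en-2-yl)cyclohexyl (diethoxyphosphoryl)acetate F1. Lemieux–Johnson cleavage of the isopropenyl group (OsO4 cat., NaIO4, 2,6-lutidine, dioxane/H2O) should then give the methyl ketone (1R,2R,4R,5S)-2-acetyl-4-[(4-methoxybenzyl)oxy]-5-methylcyclohexyl (diethoxyphosphoryl)acetate F2. Ring closure under Masamune–Roush conditions (LiCl, DBU, MeCN) returns to the route at 12.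

Step 9 (conjugate reduction). Hydride may reach C7 from the equatorial side as well, or the β,β-disubstituted enoate may react sluggishly, so that the C7 configuration is eroded. The fallback replaces substrate control on the lactone by catalyst control on the ring-opened allylic alcohol. It sets out from 12: iBu2AlH (CH2Cl2, −78 to 0 °C) should give the diol (1R,2S,4R,5S)-2-[(2Z)-4-hydroxybut-2-en-2-yl]-4-[(4-methoxybenzyl)oxy]-5-methylcyclohexan-1-ol F3. Asymmetric hydrogenation with Ru(OAc)2[(S)-BINAP] (H2, MeOH), the ligand chosen by analogy with (Z)-3,3-disubstituted allylic alcohols, should give (1R,2S,4R,5S)-2-[(2R)-4-hydroxybutan-2-yl]-4-[(4-methoxybenzyl)oxy]-5-methylcyclohexan-1-ol F4. Oxidative lactonisation of this 1,5-diol (TEMPO cat., PhI(OAc)2, CH2Cl2) returns to the route at 13.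

Step 10 (lactone opening). The tetrahedral intermediate may collapse early so that a second alkenyllithium adds to the ketone, or the lactone may be enolised and come back unchanged. The fallback passes through a Weinreb amide, whose chelated adduct cannot over-add. It sets out from 13: MeNH(OMe)·HCl and iPrMgCl (THF, −20 °C) should give (3R)-3-[(1S,2R,4S,5R)-2-hydroxy-5-[(4-methoxybenzyl)oxy]-4-methylcyclohexyl]-N-methoxy-N-methylbutanamide F5. Treatment with Me2C=CHMgBr (3 equiv, THF, 0 °C; aq. NH4Cl) returns to the route at 16.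

Further compounds
F1 | step 8 | (1R,2S,4R,5S)-4-[(4-methoxybenzyl)oxy]-5-methyl-2-(prop-1-en-2-yl)cyclohexyl (diethoxyphosphoryl)acetate | CCOP(=O)(OCC)CC(=O)O[C@@H]1C[C@H](C)[C@H](OCc2ccc(OC)cc2)C[C@H]1C(C)=C
F2 | step 8 | (1R,2R,4R,5S)-2-acetyl-4-[(4-methoxybenzyl)oxy]-5-methylcyclohexyl (diethoxyphosphoryl)acetate | CCOP(=O)(OCC)CC(=O)O[C@@H]1C[C@H](C)[C@H](OCc2ccc(OC)cc2)C[C@H]1C(C)=O
F3 | step 9 | (1R,2S,4R,5S)-2-[(2Z)-4-hydroxybut-2-en-2-yl]-4-[(4-methoxybenzyl)oxy]-5-methylcyclohexan-1-ol | O[C@@H]1C[C@H](C)[C@H](OCc2ccc(OC)cc2)C[C@H]1/C(C)=C\CO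
F4 | step 9 | (1R,2S,4R,5S)-2-[(2R)-4-hydroxybutan-2-yl]-4-[(4-methoxybenzyl)oxy]-5-methylcyclohexan-1-ol | O[C@@H]1C[C@H](C)[C@H](OCc2ccc(OC)cc2)C[C@H]1[C@H](C)CCO
F5 | step 10 | (3R)-3-[(1S,2R,4S,5R)-2-hydroxy-5-[(4-methoxybenzyl)oxy]-4-methylcyclohexyl]-N-methoxy-N-methylbutanamide | O[C@@H]1C[C@H](C)[C@H](OCc2ccc(OC)cc2)C[C@H]1[C@H](C)CC(=O)N(C)OC
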